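The heptane chain is numbered C1 (oxane carbon bearing ring B, the 3,4-dihydroxy-5-methoxyphenyl) to C7 (benzylic CH2 of ring A, the 4-hydroxy-3-methoxyphenyl); the ring oxygen joins C1 and C5 and the hydroxyl sits on C3.
Enabling feature: C1 is benzylic to the electron-rich, trioxygenated ring B and also carries the ring oxygen, so in an open-chain ring B benzyl ether of the C5 alcohol its C–H bond can be oxidised to an oxocarbenium ion that a C2=C3 enol acetate captures.
Retrosynthetic cuts, in order: C3 carbinol back to the ketone, C1–C2 (opens the oxane), C3–OAc of the enol acetate (back to a C2–C3 alkyne), O–C1 (benzyl ether), C4–C5 (propargyl addition to the ring A propanal).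
Forward: the ring A aldehyde (C5–C7) and an allenylboronate (C2–C4) are joined first, ring B with C1 is attached through oxygen, and the oxane, the only new ring, closes last by C1–C2 bond formation.
Stereochemistry: C5 (S) from chiral phosphoric acid catalysis; C1 (S) relayed from C5 through a chair transition state (2,6-cis); C3 (R) from axial hydride delivery to the chair ketone (all-cis).

Key step: step 10

Assumption: (R)-3,3'-bis(2,4,6-triisopropylphenyl)-1,1'-binaphthyl-2,2'-diyl hydrogen phosphate is taken to direct the allenylboronate to the Re face of an unbranched aliphatic aldehyde, as in the related allylboration; if the sense proved opposite, the (S)-acid would be used.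

Step 1
Reactants: 1 3-(4-hydroxy-3-methoxyphenyl)propanoic acid
Product: 2 3-(4-acetoxy-3-methoxyphenyl)propanoic acid
Conditions: Ac2O, NaOH (aq), 0 °C; then HCl (aq)
Reagents that add atoms: acetic anhydride, CC(=O)OC(C)=O
Why: Schotten–Baumann-type O-acetylation, in which the phenoxide is acylated in cold aqueous alkali while the carboxylate stays as its salt and is recovered as the acid on acidification.

Step 2
Reactants: 2 3-(4-acetoxy-3-methoxyphenyl)propanoic acid
Product: 3 4-(3-hydroxypropyl)-2-methoxyphenyl acetate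
Conditions: BH3·SMe2 (1.2 equiv), THF, 0 °C to rt; then MeOH
Reagents that add atoms: none
Why: Chemoselective borane reduction of a carboxylic acid, which proceeds through an acyloxyborane far faster than BH3 attacks the aryl ester, so the acetate should survive a small excess of reagent at low temperature.

Step 3
Reactants: 3 4-(3-hydroxypropyl)-2-methoxyphenyl acetate
Product: 4 2-methoxy-4-(3-oxopropyl)phenyl acetate
Conditions: 2,2,6,6-tetramethylpiperidin-1-oxyl (10 mol %), PhI(OAc)2, CH2Cl2, rt
Reagents that add atoms: none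
Why: Nitroxyl-catalysed (oxoammonium) oxidation of a primary alcohol with PhI(OAc)2 as terminal oxidant should stop at the aldehyde and leave the aryl acetate untouched.

Step 4
Reactants: 4 2-methoxy-4-(3-oxopropyl)phenyl acetate; 5 allenylboronic acid pinacol ester
Product: 6 4-[(3S)-3-hydroxyhex-5-yn-1-yl]-2-methoxyphenyl acetate
Conditions: (R)-3,3'-bis(2,4,6-triisopropylphenyl)-1,1'-binaphthyl-2,2'-diyl hydrogen phosphate (10 mol %), 4 Å MS, toluene, −20 °C; then H2O
Reagents that add atoms: none
Why: Chiral Brønsted acid catalysed propargylboration, in which the allenylboronate transfers its γ-carbon through a six-membered chair transition state (SE2') while the phosphoric acid hydrogen-bonds to a boronate oxygen and the formyl hydrogen, so that addition to the Re face of the aldehyde sets C5 as S.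

Step 5
Reactants: 7 3,4-dihydroxy-5-methoxybenzaldehyde
Product: 8 3,4-bis(benzyloxy)-5-methoxybenzaldehyde
Conditions: BnBr (2.3 equiv), K2CO3, DMF, 60 °C
Reagents that add atoms: benzyl bromide, BrCc1ccccc1
Why: Williamson ether synthesis, in which both phenoxides are benzylated and the aldehyde is inert.

Step 6
Reactants: 8 3,4-bis(benzyloxy)-5-methoxybenzaldehyde
Product: 9 [3,4-bis(benzyloxy)-5-methoxyphenyl]methanol
Conditions: NaBH4, MeOH/THF, 0 °C
Reagents that add atoms: none
Why: Borohydride reduction of an aromatic aldehyde to the benzylic alcohol, which leaves the aryl benzyl ethers unaffected.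

Step 7
Reactants: 9 [3,4-bis(benzyloxy)-5-methoxyphenyl]methanol
Product: 10 [3,4-bis(benzyloxy)-5-methoxyphenyl]methyl 2,2,2-trichloroethanimidate
Conditions: Cl3CCN, 1,8-diazabicyclo[5.4.0]undec-7-ene (10 mol %), CH2Cl2, 0 °C
Reagents that add atoms: trichloroacetonitrile, N#CC(Cl)(Cl)Cl
Why: Base-catalysed addition of a primary benzylic alkoxide to trichloroacetonitrile (trichloroacetimidate formation) should be fast and clean, and the imidate is used promptly after filtration through a short basic pad.

Step 8
Reactants: 6 4-[(3S)-3-hydroxyhex-5-yn-1-yl]-2-methoxyphenyl acetate; 10 [3,4-bis(benzyloxy)-5-methoxyphenyl]methyl 2,2,2-trichloroethanimidate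
Product: 11 4-[(3S)-3-{[3,4-bis(benzyloxy)-5-methoxyphenyl]methoxy}hex-5-yn-1-yl]-2-methoxyphenyl acetate
Conditions: CF3SO3H (1 mol %), Et2O/CH2Cl2, −20 to 0 °C
Reagents that add atoms: none
Why: Acid-catalysed trichloroacetimidate O-benzylation, in which the protonated imidate ionises to a stabilised benzylic cation that the C5 hydroxyl captures; the C5–O bond is never broken, so C5 stays S, and the acidic conditions spare the aryl acetate that a basic Williamson reaction would cleave.

Step 9
Reactants: 11 4-[(3S)-3-{[3,4-bis(benzyloxy)-5-methoxyphenyl]methoxy}hex-5-yn-1-yl]-2-methoxyphenyl acetate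
Product: 12 4-[(3S)-5-acetoxy-3-{[3,4-bis(benzyloxy)-5-methoxyphenyl]methoxy}hex-5-en-1-yl]-2-methoxyphenyl acetate
Conditions: [RuCl2(p-cymene)]2 (2 mol %), tri(2-furyl)phosphine (8 mol %), Na2CO3 (8 mol %), AcOH (2 equiv), toluene, 80 °C
Reagents that add atoms: acetic acid, CC(=O)O
Why: Ruthenium-catalysed Markovnikov hydro-acyloxylation of a terminal alkyne, in which acetate adds to the internal carbon of the metal-bound alkyne to give the 2-acetoxy-1-alkene under neutral conditions that tolerate the benzyl ethers and the aryl acetate.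

Step 10
Reactants: 12 4-[(3S)-5-acetoxy-3-{[3,4-bis(benzyloxy)-5-methoxyphenyl]methoxy}hex-5-en-1-yl]-2-methoxyphenyl acetate
Product: 15 4-{2-[(2S,6S)-6-[3,4-bis(benzyloxy)-5-methoxyphenyl]-4-oxooxan-2-yl]ethyl}-2-methoxyphenyl acetate, via benzylic oxocarbenium ion 13 (not isolated), via O-acetyl oxocarbenium ion 14 (not isolated)
Conditions: 2,3-dichloro-5,6-dicyano-1,4-benzoquinone (DDQ, 2 equiv), 2,6-dichloropyridine (4 equiv), 4 Å MS, ClCH2CH2Cl, rt
Reagents that add atoms: none
Why: DDQ takes an electron from the trialkoxy ring B and then the benzylic hydrogen (net hydride abstraction) to give the (E)-oxocarbenium ion 13 conjugated with ring B; the CH2 terminus of the enol acetate adds to C1, and the resulting O-acetyl oxocarbenium ion 14 gives up its acetyl group to leave the C3 ketone. The closest known reaction type is the DDQ-mediated oxidative C–H cleavage of electron-rich benzylic ethers with capture by a tethered enol acetate, a Prins/Mukaiyama-type addition to an oxidatively generated oxocarbenium ion. The oxane closes in a 6-endo-trig mode at the oxocarbenium carbon (enol-endo with respect to the nucleophile). The new C1 stereocentre is controlled by C5: in the chair transition state the C5 side chain and the aryl group of the (E)-oxocarbenium ion are both equatorial, which should give the 2,6-cis (2S,6S) ketone. The step needs site selectivity for the ring B benzylic ether C–H, which is secured because ring A carries an electron-withdrawing acetate and has no oxygen on its benzylic carbon, the O-benzyl protecting groups are unactivated phenylmethyl ethers, and the product is inductively deactivated by its ketone toward a second oxidation. 2,6-Dichloropyridine buffers the acid that forms and the molecular sieves keep water from hydrolysing the cation or the enol acetate.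

Step 11
Reactants: 15 4-{2-[(2S,6S)-6-[3,4-bis(benzyloxy)-5-methoxyphenyl]-4-oxooxan-2-yl]ethyl}-2-methoxyphenyl acetate
Product: 17 (2S,4R,6S)-2-[3,4-bis(benzyloxy)-5-methoxyphenyl]-6-[2-(4-hydroxy-3-methoxyphenyl)ethyl]oxan-4-ol, via hydroxy acetate 16 (not isolated)
Conditions: NaBH4, MeOH/THF, −20 °C; then K2CO3 (0.3 equiv), MeOH, rt
Reagents that add atoms: none
Why: Diastereoselective borohydride reduction, in which the small hydride attacks axially on the chair oxanone with both ring substituents equatorial and so should give the equatorial C3 alcohol (4R, all-cis), followed by base-catalysed transesterification of the aryl acetate only after the ketone is gone, so that retro-oxa-Michael epimerisation cannot occur.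

Step 12
Reactants: 17 (2S,4R,6S)-2-[3,4-bis(benzyloxy)-5-methoxyphenyl]-6-[2-(4-hydroxy-3-methoxyphenyl)ethyl]oxan-4-ol
Product: 18 (2S,4R,6S)-2-(3,4-dihydroxy-5-methoxyphenyl)-6-[2-(4-hydroxy-3-methoxyphenyl)ethyl]oxan-4-ol
Conditions: H2 (1 atm), Pd/C (10 wt %), EtOAc/MeOH, rt
Reagents that add atoms: none
Why: Catalytic hydrogenolysis (O-debenzylation) of the two aryl benzyl ethers under neutral conditions, which should be much faster than cleavage of the benzylic C1–O bond of the oxane if the reaction is stopped after two equivalents of H2.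

Compound list
1 | 3-(4-hydroxy-3-methoxyphenyl)propanoic acid | COc1cc(CCC(=O)O)ccc1O | starting material
2 | 3-(4-acetoxy-3-methoxyphenyl)propanoic acid | COc1cc(CCC(=O)O)ccc1OC(C)=O | intermediate
3 | 4-(3-hydroxypropyl)-2-methoxyphenyl acetate | COc1cc(CCCO)ccc1OC(C)=O | intermediate
4 | 2-methoxy-4-(3-oxopropyl)phenyl acetate | COc1cc(CCC=O)ccc1OC(C)=O | intermediate
5 | allenylboronic acid pinacol ester (4,4,5,5-tetramethyl-2-(propa-1,2-dien-1-yl)-1,3,2-dioxaborolane) | C=C=CB1OC(C)(C)C(C)(C)O1 | starting material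
6 | 4-[(3S)-3-hydroxyhex-5-yn-1-yl]-2-methoxyphenyl acetate | COc1cc(CC[C@H](O)CC#C)ccc1OC(C)=O | intermediate
7 | 3,4-dihydroxy-5-methoxybenzaldehyde | COc1cc(C=O)cc(O)c1O | starting material
8 | 3,4-bis(benzyloxy)-5-methoxybenzaldehyde | COc1cc(C=O)cc(OCc2ccccc2)c1OCc1ccccc1 | intermediate
9 | [3,4-bis(benzyloxy)-5-methoxyphenyl]methanol | COc1cc(CO)cc(OCc2ccccc2)c1OCc1ccccc1 | intermediate
10 | [3,4-bis(benzyloxy)-5-methoxyphenyl]methyl 2,2,2-trichloroethanimidate | COc1cc(COC(=N)C(Cl)(Cl)Cl)cc(OCc2ccccc2)c1OCc1ccccc1 | intermediate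
11 | 4-[(3S)-3-{[3,4-bis(benzyloxy)-5-methoxyphenyl]methoxy}hex-5-yn-1-yl]-2-methoxyphenyl acetate | COc1cc(CC[C@H](OCc2cc(OCc3ccccc3)c(OCc3ccccc3)c(OC)c2)CC#C)ccc1OC(C)=O | intermediate
12 | 4-[(3S)-5-acetoxy-3-{[3,4-bis(benzyloxy)-5-methoxyphenyl]methoxy}hex-5-en-1-yl]-2-methoxyphenyl acetate | COc1cc(CC[C@H](OCc2cc(OCc3ccccc3)c(OCc3ccccc3)c(OC)c2)CC(=C)OC(C)=O)ccc1OC(C)=O | intermediate
13 | (E)-benzylic oxocarbenium ion: {[3,4-bis(benzyloxy)-5-methoxyphenyl]methylidene}[(3S)-5-acetoxy-1-(4-acetoxy-3-methoxyphenyl)hex-5-en-3-yl]oxonium | COc1cc(CC[C@H](/[O+]=C/c2cc(OCc3ccccc3)c(OCc3ccccc3)c(OC)c2)CC(=C)OC(C)=O)ccc1OC(C)=O | intermediate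
14 | O-acetyl oxocarbenium ion: acetyl{(2S,6S)-2-[2-(4-acetoxy-3-methoxyphenyl)ethyl]-6-[3,4-bis(benzyloxy)-5-methoxyphenyl]oxan-4-ylidene}oxonium | COc1cc(CC[C@H]2CC(=[O+]C(C)=O)C[C@@H](c3cc(OCc4ccccc4)c(OCc4ccccc4)c(OC)c3)O2)ccc1OC(C)=O | intermediate
15 | 4-{2-[(2S,6S)-6-[3,4-bis(benzyloxy)-5-methoxyphenyl]-4-oxooxan-2-yl]ethyl}-2-methoxyphenyl acetate | COc1cc(CC[C@H]2CC(=O)C[C@@H](c3cc(OCc4ccccc4)c(OCc4ccccc4)c(OC)c3)O2)ccc1OC(C)=O | intermediate
16 | 4-{2-[(2S,4R,6S)-6-[3,4-bis(benzyloxy)-5-methoxyphenyl]-4-hydroxyoxan-2-yl]ethyl}-2-methoxyphenyl acetate | COc1cc(CC[C@H]2C[C@@H](O)C[C@@H](c3cc(OCc4ccccc4)c(OCc4ccccc4)c(OC)c3)O2)ccc1OC(C)=O | intermediate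
17 | (2S,4R,6S)-2-[3,4-bis(benzyloxy)-5-methoxyphenyl]-6-[2-(4-hydroxy-3-methoxyphenyl)ethyl]oxan-4-ol | COc1cc(CC[C@H]2C[C@@H](O)C[C@@H](c3cc(OCc4ccccc4)c(OCc4ccccc4)c(OC)c3)O2)ccc1O | intermediate
18 | (2S,4R,6S)-2-(3,4-dihydroxy-5-methoxyphenyl)-6-[2-(4-hydroxy-3-methoxyphenyl)ethyl]oxan-4-ol | COc1cc(CC[C@H]2C[C@@H](O)C[C@@H](c3cc(O)c(O)c(OC)c3)O2)ccc1O | target

Total step count: 12. Longest linear sequence: 9 steps (steps 1–4 and 8–12, from compound 1).

Steps most likely to fail

Step 10. Hydride abstraction may be slow, because the central alkoxy group of ring B is twisted out of conjugation and the two flanking ones are meta to the benzylic carbon. Hydrolysis of the enol acetate or of the cation, or oxidation at another site, may then compete. The fallback generates the same C1 oxocarbenium ion by condensation instead of oxidation and still closes the C1–C2 bond. It sets out from aldehyde 4: asymmetric addition of tributyl{2-[(trimethylsilyl)methyl]prop-2-en-1-yl}stannane under (R)-1,1'-bi-2-naphthol/Ti(OiPr)4 catalysis (CH2Cl2, −20 °C) should give 4-[(3S)-3-hydroxy-5-[(trimethylsilyl)methyl]hex-5-en-1-yl]-2-methoxyphenyl acetate F1. Condensation of this alcohol with aldehyde 8 under Me3SiOSO2CF3 (Et2O, −78 °C) should close the ring by an intramolecular Sakurai addition through the same chair, giving 4-{2-[(2S,6S)-6-[3,4-bis(benzyloxy)-5-methoxyphenyl]-4-methylideneoxan-2-yl]ethyl}-2-methoxyphenyl acetate F2. Lemieux–Johnson cleavage of the exocyclic alkene (OsO4 cat., NaIO4, 2,6-lutidine, dioxane/H2O) comes back to the route at ketone 15.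

Step 4. Face discrimination by the phosphoric acid may be insufficient for an unbranched aliphatic aldehyde, and some allenyl carbinol may arise from α-attack of the boronate. The fallback sets C5 by asymmetric allylation and closes the oxane by a Prins cyclisation. It sets out from aldehyde 4: Keck allylation (allyltributylstannane, (R)-1,1'-bi-2-naphthol, Ti(OiPr)4, CH2Cl2, −20 °C) should give 4-[(3S)-3-hydroxyhex-5-en-1-yl]-2-methoxyphenyl acetate F3. Prins cyclisation of this alcohol with aldehyde 8 in CF3CO2H/CH2Cl2 at 0 °C should give the all-cis ester (2S,4R,6S)-2-[2-(4-acetoxy-3-methoxyphenyl)ethyl]-6-[3,4-bis(benzyloxy)-5-methoxyphenyl]oxan-4-yl trifluoroacetate F4. K2CO3 in MeOH then cleaves the trifluoroacetate and the aryl acetate, and the route is rejoined at compound 17.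

Step 8. Ionisation of the electron-rich imidate may outrun capture by the hindered secondary alcohol, so that rearrangement to the N-benzyl trichloroacetamide or Friedel–Crafts self-alkylation of ring B consumes the reagent. The fallback is a reductive etherification, which also makes steps 6 and 7 unnecessary. It sets out from alcohol 6: Me3SiCl and imidazole (CH2Cl2, 0 °C) should give 2-methoxy-4-[(3S)-3-[(trimethylsilyl)oxy]hex-5-yn-1-yl]phenyl acetate F5. With aldehyde 8, Et3SiH and catalytic Me3SiOSO2CF3 (CH2Cl2, −78 °C) this silyl ether should be converted, through the silyl-activated oxocarbenium ion and hydride transfer, directly into ether 11, where the route is rejoined.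

Further compounds
F1 | step 10 | 4-[(3S)-3-hydroxy-5-[(trimethylsilyl)methyl]hex-5-en-1-yl]-2-methoxyphenyl acetate | COc1cc(CC[C@H](O)CC(=C)C[Si](C)(C)C)ccc1OC(C)=O
F2 | step 10 | 4-{2-[(2S,6S)-6-[3,4-bis(benzyloxy)-5-methoxyphenyl]-4-methylideneoxan-2-yl]ethyl}-2-methoxyphenyl acetate | COc1cc(CC[C@H]2CC(=C)C[C@@H](c3cc(OCc4ccccc4)c(OCc4ccccc4)c(OC)c3)O2)ccc1OC(C)=O
F3 | step 4 | 4-[(3S)-3-hydroxyhex-5-en-1-yl]-2-methoxyphenyl acetate | COc1cc(CC[C@H](O)CC=C)ccc1OC(C)=O
F4 | step 4 | (2S,4R,6S)-2-[2-(4-acetoxy-3-methoxyphenyl)ethyl]-6-[3,4-bis(benzyloxy)-5-methoxyphenyl]oxan-4-yl trifluoroacetate | COc1cc(CC[C@H]2C[C@@H](OC(=O)C(F)(F)F)C[C@@H](c3cc(OCc4ccccc4)c(OCc4ccccc4)c(OC)c3)O2)ccc1OC(C)=O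
F5 | step 8 | 2-methoxy-4-[(3S)-3-[(trimethylsilyl)oxy]hex-5-yn-1-yl]phenyl acetate | COc1cc(CC[C@H](O[Si](C)(C)C)CC#C)ccc1OC(C)=O
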